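**Retrosynthetic overview**
1. The target comes from a cis-fused pentacyclic β-keto lactone by hydrolysis and loss of CO2. In that lactone a C3 carboxyl is tied to the 2'-oxygen as ring E, a traceless tether.
2. The keto lactone comes from a ring B/D salicylaldehyde and 4,5,7-trihydroxycoumarin in one operation. That operation makes C2–C3 (Knoevenagel), moves the acyl group from the ring A oxygen to the ring B oxygen (ring E closes), and closes O1–C2 enantioselectively (ring C closes).
3. The salicylaldehyde comes from 2,4-dihydroxybenzaldehyde by C5 Friedel–Crafts prenylation, then prenal annulation at C3/O4 (ring D).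
4. The trihydroxycoumarin comes from phloroglucinol and ethyl cyanoacetate (Houben–Hoesch).
5. Ring order: A and B are bought; D is formed first; the sacrificial coumarin lactone is made on the other branch; E and C close together; E leaves as CO2.

Assumption: the quinidine-derived thiourea is taken to give the 2S series. This is checked by CD on the product (2S flavanones show a positive band near 330 nm and a negative band near 290 nm). If the sense is reversed, the quinine-derived pseudoenantiomer is used under the same conditions.

**Step 1**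
Reactants: 1 2,4-dihydroxybenzaldehyde; 2 2-methylbut-3-en-2-ol
Product: 3 2,4-dihydroxy-5-(3-methylbut-2-en-1-yl)benzaldehyde
Conditions: BF3·OEt2 (0.3 equiv), 1,4-dioxane, rt, 4 h
Reagents that add atoms: 2-methylbut-3-en-2-ol (compound 2), CC(C)(O)C=C
Why: Friedel–Crafts prenylation, in which BF3 ionises the tertiary allylic alcohol to the dimethylallyl cation and its primary terminus is captured at C5 (ortho to the 4-OH, para to the 2-OH, far less crowded than C3), so 3 is the main monoalkylation product (about 30 %, separated from the 3-prenyl isomer on silica; no stereocentre).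

**Step 2**
Reactants: 3 2,4-dihydroxy-5-(3-methylbut-2-en-1-yl)benzaldehyde; 4 3-methylbut-2-enal (prenal)
Product: 6 5-hydroxy-2,2-dimethyl-8-(3-methylbut-2-en-1-yl)-2H-chromene-6-carbaldehyde, via ortho-quinone methide 5 (not isolated)
Conditions: (H3NCH2CH2NH3)(OAc)2 (ethylenediammonium diacetate, 10 mol%), xylene, reflux, 10 h
Reagents that add atoms: 3-methylbut-2-enal (compound 4), CC(C)=CC=O
Why: Formal [3+3] chromene annulation (Knoevenagel-type aldol, dehydration, oxa-6π electrocyclisation), in which C3 is the only free nucleophilic carbon and the 2-OH stays chelated to the formyl group, so 5 forms on and closes through the 4-oxygen to give ring D with the required regiochemistry and no stereocentre.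

**Step 3**
Reactants: 7 phloroglucinol; 8 ethyl cyanoacetate
Product: 10 4,5,7-trihydroxy-2H-chromen-2-one, via ketimine ester 9 (not isolated)
Conditions: ZnCl2, HCl (g), Et2O, 0 °C to rt; then H2O, reflux
Reagents that add atoms: ethyl cyanoacetate (compound 8), CCOC(=O)CC#N; water, O
Why: Houben–Hoesch acylation of the very electron-rich arene by the activated nitrile gives 9, and hot water then hydrolyses the C=N bond while an ortho-hydroxyl lactonises onto the ester, a classical protecting-group-free 4-hydroxycoumarin synthesis.

**Step 4 (key step)**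
Reactants: 6 5-hydroxy-2,2-dimethyl-8-(3-methylbut-2-en-1-yl)-2H-chromene-6-carbaldehyde (1.05 equiv); 10 4,5,7-trihydroxy-2H-chromen-2-one
Product: 13 (2S,3S)-cis keto lactone (the target bearing a C3 carboxyl lactonised onto O2'), via arylidene chromanedione 11 (not isolated), via aroylcoumarin 12 (not isolated)
Conditions: N-[3,5-bis(trifluoromethyl)phenyl]-N'-[(9R)-6'-methoxycinchonan-9-yl]thiourea (C29H28F6N4OS, 10 mol%), 4 Å MS, toluene/2-MeTHF 3:1, 30 °C, 24 h, then −25 °C, 48 h, one pot; silica plug, recrystallise
Reagents that add atoms: none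
Why: Proposed new method: the quinuclidinium salt of acidic 10 condenses with the aldehyde (Knoevenagel) to give 11, whose ortho-phenol attacks the adjacent lactone carbonyl and releases the ring A phenol (translactonisation, known for 4-hydroxycoumarins and salicylaldehydes) to give 12 with ring E closed; once 10 is consumed the freed base deprotonates a ring A ortho-hydroxyl while the thiourea binds the 1,3-dicarbonyl, so O1 adds to one face of C2 (2S, ring C closed) and C3 is protonated to the favoured cis-fused 3S epimer; the closest known reaction type is the cinchona-thiourea-catalysed intramolecular oxa-Michael cyclisation of 2'-hydroxyaryl alkylidene β-keto esters to flavanone-3-carboxylates, and closure should be favoured because the second ortho-hydroxyl keeps the carbonyl chelate, as in 2',6'-dihydroxychalcones.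

**Step 5**
Reactants: 13 (2S,3S)-cis keto lactone
Product: 15 target, via keto acid 14 (not isolated)
Conditions: AcOH/H2O/THF 1:1:4, 45 °C, 6 h, N2
Reagents that add atoms: water, O
Why: Hydrolysis of the activated aryl β-keto lactone followed by β-keto acid decarboxylation through the usual cyclic transition state, in which water opens ring E to 14, CO2 leaves and the enol tautomerises, so C3 is erased, the 2'-OH is freed, the bonds at C2 are untouched, and the absence of base keeps retro-oxa-Michael racemisation shut.

**Compound list**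
1 | 2,4-dihydroxybenzaldehyde | O=Cc1ccc(O)cc1O | starting material
2 | 2-methylbut-3-en-2-ol | CC(C)(O)C=C | starting material
3 | 2,4-dihydroxy-5-(3-methylbut-2-en-1-yl)benzaldehyde | CC(C)=CCc1cc(C=O)c(O)cc1O | intermediate
4 | 3-methylbut-2-enal (prenal) | CC(C)=CC=O | starting material
5 | 2-hydroxy-3-(3-methylbut-2-en-1-ylidene)-5-(3-methylbut-2-en-1-yl)-4-oxocyclohexa-1,5-diene-1-carbaldehyde, dienyl arm syn to the C4 carbonyl (not isolated) | O=CC1=C(O)/C(=C/C=C(C)C)C(=O)C(CC=C(C)C)=C1 | intermediate
6 | 5-hydroxy-2,2-dimethyl-8-(3-methylbut-2-en-1-yl)-2H-chromene-6-carbaldehyde | CC(C)=CCc1cc(C=O)c(O)c2c1OC(C)(C)C=C2 | intermediate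
7 | phloroglucinol (benzene-1,3,5-triol) | Oc1cc(O)cc(O)c1 | starting material
8 | ethyl cyanoacetate | CCOC(=O)CC#N | starting material
9 | ethyl 3-imino-3-(2,4,6-trihydroxyphenyl)propanoate, formed as its hydrochloride (not isolated) | CCOC(=O)CC(=N)c1c(O)cc(O)cc1O | intermediate
10 | 4,5,7-trihydroxy-2H-chromen-2-one | O=C1C=C(O)c2c(O)cc(O)cc2O1 | intermediate
11 | 3-{[5-hydroxy-2,2-dimethyl-8-(3-methylbut-2-en-1-yl)-2H-chromen-6-yl]methylidene}-5,7-dihydroxychromane-2,4-dione, E/Z interconverting (not isolated) | CC(C)=CCc1cc(C=C2C(=O)Oc3cc(O)cc(O)c3C2=O)c(O)c2c1OC(C)(C)C=C2 | intermediate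
12 | 8,8-dimethyl-6-(3-methylbut-2-en-1-yl)-3-(2,4,6-trihydroxybenzoyl)-2H,8H-pyrano[2,3-f]chromen-2-one (not isolated) | CC(C)=CCc1cc2C=C(C(=O)c3c(O)cc(O)cc3O)C(=O)Oc2c2c1OC(C)(C)C=C2 | intermediate
13 | cis-fused pentacyclic keto lactone: (2S,3S)-5,7-dihydroxy-4-oxo-2-arylchromane-3-carboxylic acid lactonised onto the aryl 2'-oxygen; the aryl group is the 2,2-dimethyl-8-prenyl-2H-chromene unit bound through C6 to C2 and through O5 to the carboxyl; H2 and H3 cis (flavanone numbering) | CC(C)=CCc1cc2c(OC(=O)[C@H]3[C@@H]2Oc2cc(O)cc(O)c2C3=O)c2c1OC(C)(C)C=C2 | intermediate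
14 | (2S)-5,7-dihydroxy-2-[5-hydroxy-2,2-dimethyl-8-(3-methylbut-2-en-1-yl)-2H-chromen-6-yl]-4-oxochromane-3-carboxylic acid, C3 labile (not isolated) | CC(C)=CCc1cc([C@@H]2C(C(=O)O)C(=O)c3c(O)cc(O)cc3O2)c(O)c2c1OC(C)(C)C=C2 | intermediate
15 | (2S)-5,7-dihydroxy-2-[5-hydroxy-2,2-dimethyl-8-(3-methylbut-2-en-1-yl)-2H-chromen-6-yl]-2,3-dihydro-4H-chromen-4-one | CC(C)=CCc1cc([C@@H]2CC(=O)c3c(O)cc(O)cc3O2)c(O)c2c1OC(C)(C)C=C2 | target

**Totals**
- Total step count: 5.
- Longest linear sequence: 4 (1 → 3 → 6 → 13 → 15).

**Steps most likely to fail**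

Step 4. The risks are that closure of 12 to 13 is incomplete, that an uncatalysed racemic closure competes, or that the enantiomeric excess is low. The fallback sets out from 6 and 10 and comes back at 15. It gives up stereocontrol in the union and recovers it by resolution. Heating 6 and 10 with piperidinium acetate (10 mol%) in EtOH/H2O 9:1 at reflux runs through 11 and 12 to the racemic cis keto lactone F1. F1 is hydrolysed in the same pot to the racemic keto acid F2, which loses CO2 to give the racemic target F3. Preparative chromatography on an amylose tris(3,5-dimethylphenylcarbamate) phase delivers 15. The unwanted (2R)-enantiomer F4 is returned to F3 with NaOAc in warm EtOH and recycled.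

Step 5. The risks are partial racemisation or acid damage to the chromene during the aqueous acid treatment. The fallback sets out from 13 and comes back at 15. It opens the lactone with an alcohol instead of water and removes the carboxyl under neutral palladium catalysis. Allyl alcohol (5 equiv) in toluene at 60 °C gives allyl (2S)-5,7-dihydroxy-2-[5-hydroxy-2,2-dimethyl-8-(3-methylbut-2-en-1-yl)-2H-chromen-6-yl]-4-oxochromane-3-carboxylate F5. Pd(PPh3)4 (2 mol%) and N-methylaniline in THF at rt then take off the allyl group. The resulting 14 loses CO2 at rt to give 15.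

Step 1. The risks are a low yield, the 3-prenyl isomer, and acid-induced chroman formation. The fallback sets out from 1 and comes back at 6. It builds ring D first and places the prenyl group by sigmatropy instead of cation chemistry. Compounds 1 and 4 under the step 2 conditions give 5-hydroxy-2,2-dimethyl-2H-chromene-6-carbaldehyde F6. Prenyl bromide and K2CO3 in DMF give 2,2-dimethyl-5-[(3-methylbut-2-en-1-yl)oxy]-2H-chromene-6-carbaldehyde F7. In N,N-diethylaniline at 200 °C both ortho positions are blocked, so a Claisen shift followed by a Cope shift carries the prenyl group, with normal connectivity, to the para carbon C8 and gives 6. This is one step longer than the main route.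

**Further compounds**
F1 | step 4 | racemic cis keto lactone (racemate of 13) | CC(C)=CCc1cc2c(OC(=O)C3C2Oc2cc(O)cc(O)c2C3=O)c2c1OC(C)(C)C=C2
F2 | step 4 | racemic keto acid (racemate of 14) | CC(C)=CCc1cc(C2C(C(=O)O)C(=O)c3c(O)cc(O)cc3O2)c(O)c2c1OC(C)(C)C=C2
F3 | step 4 | racemic target | CC(C)=CCc1cc(C2CC(=O)c3c(O)cc(O)cc3O2)c(O)c2c1OC(C)(C)C=C2
F4 | step 4 | (2R)-enantiomer of the target | CC(C)=CCc1cc([C@H]2CC(=O)c3c(O)cc(O)cc3O2)c(O)c2c1OC(C)(C)C=C2
F5 | step 5 | allyl (2S)-5,7-dihydroxy-2-[5-hydroxy-2,2-dimethyl-8-(3-methylbut-2-en-1-yl)-2H-chromen-6-yl]-4-oxochromane-3-carboxylate | CC(C)=CCc1cc([C@@H]2C(C(=O)OCC=C)C(=O)c3c(O)cc(O)cc3O2)c(O)c2c1OC(C)(C)C=C2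
F6 | step 1 | 5-hydroxy-2,2-dimethyl-2H-chromene-6-carbaldehyde | O=Cc1ccc2OC(C)(C)C=Cc2c1O
F7 | step 1 | 2,2-dimethyl-5-[(3-methylbut-2-en-1-yl)oxy]-2H-chromene-6-carbaldehyde | O=Cc1ccc2OC(C)(C)C=Cc2c1OCC=C(C)C
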